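The route rests on cutting the diaryl ether bond between C1 of ring A (the anisole ring, where C1 lies between the C2 methoxy carbon and the C6 carbon carrying the ethano bridge) and the phenolic oxygen of the meta-substituted ring B. A copper-catalysed intramolecular Ullmann etherification closes the 18-membered ring in one operation: the bromine at C1 of ring A fixes the site, the neighbouring methoxy oxygen can assist copper, and the two saturated CH2CH2 bridges let the chain ends meet. The precursor is an open-chain bromo phenol in which ring C keeps its hydroxyl as a benzyl ether; it is built by one SNAr and two Wittig reactions.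

Key step: step 9

Remarks on the chemistry:
- Ring letters: ring A is the methoxy-bearing ring (C1 carries the macrocyclic ether oxygen, C2 the methoxy group, C6 the ethano bridge). Ring B is the meta-linked ring attached to that ether oxygen. Ring C is the ring with the free hydroxyl. Ring D is the para-linked ring.
- Assumption: both Wittig products are carried forward as E/Z mixtures, because both double bonds are saturated in step 8.
- The target has no stereocenter.

Step 1
Reactants: 1 4-(benzyloxy)-3-hydroxybenzaldehyde; 2 4-fluorobenzonitrile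
Product: 3 4-[2-(benzyloxy)-5-formylphenoxy]benzonitrile
Conditions: K2CO3, DMF, 100 °C
Reagents that add atoms: none
Why: Nucleophilic aromatic substitution (SNAr): the phenoxide of 1 should displace the fluoride para to the nitrile, and the benzyl ether already in 1 fixes which ring C oxygen is arylated.

Step 2
Reactants: 4 3-hydroxybenzyl alcohol
Product: 5 (3-hydroxybenzyl)triphenylphosphonium bromide
Conditions: PPh3·HBr, MeCN, reflux
Reagents that add atoms: triphenylphosphine hydrobromide, [Br-].c1ccc(cc1)[PH+](c1ccccc1)c1ccccc1
Why: Direct phosphonium salt formation from a benzylic alcohol; the acid activates the benzylic hydroxyl for substitution by the phosphine while the phenol stays untouched.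

Step 3
Reactants: 3 4-[2-(benzyloxy)-5-formylphenoxy]benzonitrile; 5 (3-hydroxybenzyl)triphenylphosphonium bromide
Product: 6 4-{2-(benzyloxy)-5-[2-(3-hydroxyphenyl)ethenyl]phenoxy}benzonitrile (E/Z mixture)
Conditions: KOtBu (2.5 equiv), THF, 0 °C to rt
Reagents that add atoms: none
Why: Wittig olefination; a second equivalent of base covers the phenol, whose meta oxido group cannot quench the benzylic ylide carbon by conjugation, and the nitrile should be inert to the semistabilised ylide.

Step 4
Reactants: 6 4-{2-(benzyloxy)-5-[2-(3-hydroxyphenyl)ethenyl]phenoxy}benzonitrile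
Product: 8 4-{2-(benzyloxy)-5-[2-(3-hydroxyphenyl)ethenyl]phenoxy}benzaldehyde (E/Z mixture), via N-aluminio aldimine 7 (not isolated)
Conditions: iBu2AlH (DIBAL-H, 3 equiv), CH2Cl2, −78 to −40 °C; then 1 M HCl, 0 °C to rt
Reagents that add atoms: water, O
Why: Partial reduction of a nitrile by hydroalumination; the first equivalent of hydride is spent on the phenol, the reduction should stop at the aluminium aldimine 7, and aqueous acid hydrolyses it to the aldehyde while the benzyl ether, diaryl ether and stilbene stay intact.

Step 5
Reactants: 9 2-bromo-3-methoxybenzaldehyde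
Product: 10 (2-bromo-3-methoxyphenyl)methanol
Conditions: NaBH4, MeOH, 0 °C
Reagents that add atoms: none
Why: Borohydride reduction of an aryl aldehyde to the benzylic alcohol; the aryl bromide is not touched.

Step 6
Reactants: 10 (2-bromo-3-methoxyphenyl)methanol
Product: 11 (2-bromo-3-methoxybenzyl)triphenylphosphonium bromide
Conditions: PPh3·HBr, MeCN, reflux
Reagents that add atoms: triphenylphosphine hydrobromide, [Br-].c1ccc(cc1)[PH+](c1ccccc1)c1ccccc1
Why: Direct phosphonium salt formation from a benzylic alcohol, as in step 2; the aryl C–Br bond does not react with the phosphine.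

Step 7
Reactants: 8 4-{2-(benzyloxy)-5-[2-(3-hydroxyphenyl)ethenyl]phenoxy}benzaldehyde; 11 (2-bromo-3-methoxybenzyl)triphenylphosphonium bromide
Product: 12 3-{2-[4-(benzyloxy)-3-{4-[2-(2-bromo-3-methoxyphenyl)ethenyl]phenoxy}phenyl]ethenyl}phenol (mixture of alkene isomers)
Conditions: 11 (1.3 equiv), KOtBu (2.5 equiv), THF, 0 °C to rt
Reagents that add atoms: none
Why: Wittig olefination; the phenoxide of 8 is remote from and not conjugated with the aldehyde, so the aldehyde should keep its reactivity, and ortho-bromobenzyl ylides are well behaved.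

Step 8
Reactants: 12 3-{2-[4-(benzyloxy)-3-{4-[2-(2-bromo-3-methoxyphenyl)ethenyl]phenoxy}phenyl]ethenyl}phenol
Product: 13 3-{2-[4-(benzyloxy)-3-{4-[2-(2-bromo-3-methoxyphenyl)ethyl]phenoxy}phenyl]ethyl}phenol
Conditions: TsNHNH2 (excess, added in portions), NaOAc, THF/H2O (1:1), reflux
Reagents that add atoms: none
Why: Diimide reduction; diimide generated from the sulfonyl hydrazide transfers two hydrogens to each stilbene double bond in a concerted way and should leave the aryl C–Br bond and the benzyl ether intact.

Step 9
Reactants: 13 3-{2-[4-(benzyloxy)-3-{4-[2-(2-bromo-3-methoxyphenyl)ethyl]phenoxy}phenyl]ethyl}phenol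
Product: 14 O-benzyl macrocycle (the target with the ring C hydroxyl as its benzyl ether)
Conditions: CuI (30 mol %), picolinic acid (60 mol %), K3PO4, DMSO, 100 °C, argon, slow addition of 13 (final 0.003 M)
Reagents that add atoms: none
Why: The phenoxide of ring B binds picolinate-ligated monovalent copper, the C1–Br bond of ring A adds oxidatively to give a trivalent copper aryl phenoxide, and reductive elimination forms the C1–O bond and returns monovalent copper. The closest known reaction type is the intramolecular Ullmann diaryl ether synthesis used for macrocyclic diaryl ethers, run here with a ligand system suited to ortho-hindered aryl halides. The 18-membered ring is closed end to end by intramolecular O-arylation at an sp2 carbon (ipso substitution of bromide), helped by the two flexible ethano bridges. No stereocenter is formed. The step needs ring closure to beat oligomerisation, which high dilution with slow addition should secure. Site and chemoselectivity are fixed because 13 holds a single aryl bromide and a single free phenol (the ring C oxygen is benzylated), and the C2 methoxy oxygen can assist copper at the neighbouring C1.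

Step 10
Reactants: 14 O-benzyl macrocycle
Product: 15 target macrocycle CNP0309263.0 (marchantin-type bis(bibenzyl) with the methoxy group on ring A and a free hydroxyl on ring C)
Conditions: H2 (1 atm), 10% Pd/C, EtOAc/MeOH, rt
Reagents that add atoms: none
Why: Hydrogenolysis of the benzyl ether should free the ring C phenol; the diaryl ethers and the methyl ether are stable under these conditions.

Compound list
1 | 4-(benzyloxy)-3-hydroxybenzaldehyde | O=Cc1ccc(OCc2ccccc2)c(O)c1 | starting material
2 | 4-fluorobenzonitrile | N#Cc1ccc(F)cc1 | starting material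
3 | 4-[2-(benzyloxy)-5-formylphenoxy]benzonitrile | O=Cc1ccc(OCc2ccccc2)c(Oc2ccc(C#N)cc2)c1 | intermediate
4 | 3-hydroxybenzyl alcohol | OCc1cccc(O)c1 | starting material
5 | (3-hydroxybenzyl)triphenylphosphonium bromide | [Br-].Oc1cccc(C[P+](c2ccccc2)(c2ccccc2)c2ccccc2)c1 | intermediate
6 | 4-{2-(benzyloxy)-5-[2-(3-hydroxyphenyl)ethenyl]phenoxy}benzonitrile (E/Z mixture) | N#Cc1ccc(Oc2cc(C=Cc3cccc(O)c3)ccc2OCc2ccccc2)cc1 | intermediate
7 | N-aluminio aldimine (N-diisobutylaluminium imine of 8, phenol as diisobutylaluminium phenoxide; not isolated) | CC(C)C[Al](CC(C)C)N=Cc1ccc(Oc2cc(C=Cc3cccc(O[Al](CC(C)C)CC(C)C)c3)ccc2OCc2ccccc2)cc1 | intermediate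
8 | 4-{2-(benzyloxy)-5-[2-(3-hydroxyphenyl)ethenyl]phenoxy}benzaldehyde (E/Z mixture) | O=Cc1ccc(Oc2cc(C=Cc3cccc(O)c3)ccc2OCc2ccccc2)cc1 | intermediate
9 | 2-bromo-3-methoxybenzaldehyde | COc1cccc(C=O)c1Br | starting material
10 | (2-bromo-3-methoxyphenyl)methanol | COc1cccc(CO)c1Br | intermediate
11 | (2-bromo-3-methoxybenzyl)triphenylphosphonium bromide | [Br-].COc1cccc(C[P+](c2ccccc2)(c2ccccc2)c2ccccc2)c1Br | intermediate
12 | 3-{2-[4-(benzyloxy)-3-{4-[2-(2-bromo-3-methoxyphenyl)ethenyl]phenoxy}phenyl]ethenyl}phenol (mixture of alkene isomers) | COc1cccc(C=Cc2ccc(Oc3cc(C=Cc4cccc(O)c4)ccc3OCc3ccccc3)cc2)c1Br | intermediate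
13 | 3-{2-[4-(benzyloxy)-3-{4-[2-(2-bromo-3-methoxyphenyl)ethyl]phenoxy}phenyl]ethyl}phenol | COc1cccc(CCc2ccc(Oc3cc(CCc4cccc(O)c4)ccc3OCc3ccccc3)cc2)c1Br | intermediate
14 | O-benzyl macrocycle (target with the ring C hydroxyl as benzyl ether) | COc1cccc2c1Oc1cccc(c1)CCc1ccc(OCc3ccccc3)c(c1)Oc1ccc(cc1)CC2 | intermediate
15 | target macrocycle CNP0309263.0 | COc1cccc2c1Oc1cccc(c1)CCc1ccc(O)c(c1)Oc1ccc(cc1)CC2 | target

Total step count: 10. Longest linear sequence: 7 steps (steps 1, 3, 4, 7, 8, 9 and 10, from compound 1).

Steps most likely to fail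

Step 9. Oxidative addition at the doubly ortho-substituted, electron-rich C1 of ring A may be slow, so that intermolecular coupling to oligomers or reductive loss of bromine takes over. The fallback reverses the polarity of ring A. It sets out from 13: Miyaura borylation (bis(pinacolato)diboron, Pd(OAc)2/SPhos, KOAc, dioxane, 100 °C) should give 3-{2-[4-(benzyloxy)-3-{4-[2-(3-methoxy-2-(4,4,5,5-tetramethyl-1,3,2-dioxaborolan-2-yl)phenyl)ethyl]phenoxy}phenyl]ethyl}phenol F1. An oxidative Chan–Lam macrocyclisation (Cu(OAc)2, pyridine, 4 Å MS, O2, MeCN, high dilution) would then join the same ring A carbon to the ring B oxygen and come back to the route at 14.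

Step 8. Diimide may disproportionate faster than it reduces, leaving one or both stilbene units partly unsaturated even after repeated charges. The fallback replaces transfer of hydrogen from diimide by heterogeneous catalytic hydrogenation. It sets out from 12 and uses H2 (3 bar) over sulfided 5% Pt/C in EtOAc, a catalyst that saturates alkenes without hydrogenolysis of aryl C–Br bonds or benzyl ethers, and comes back to the route at 13. It makes no new compound, F0.

Step 3. The ylide carries a phenoxide, so it may be poorly soluble and sluggish, leaving aldehyde unconverted. The fallback builds the same double bond by a Heck reaction. It sets out from 3: methylenation (methyltriphenylphosphonium bromide, KOtBu, THF) should give 4-[2-(benzyloxy)-5-ethenylphenoxy]benzonitrile F2. Heck arylation with 3-iodophenol (Pd(OAc)2, P(o-tol)3, Et3N, DMF, 100 °C) should then give 4-{2-(benzyloxy)-5-[(E)-2-(3-hydroxyphenyl)ethenyl]phenoxy}benzonitrile F3. F3 is the E isomer of 6 and comes back to the route at 6 for step 4.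

Further compounds
F1 | step 9 | 3-{2-[4-(benzyloxy)-3-{4-[2-(3-methoxy-2-(4,4,5,5-tetramethyl-1,3,2-dioxaborolan-2-yl)phenyl)ethyl]phenoxy}phenyl]ethyl}phenol | COc1cccc(CCc2ccc(Oc3cc(CCc4cccc(O)c4)ccc3OCc3ccccc3)cc2)c1B1OC(C)(C)C(C)(C)O1
F0 | step 8 | none | none
F2 | step 3 | 4-[2-(benzyloxy)-5-ethenylphenoxy]benzonitrile | C=Cc1ccc(OCc2ccccc2)c(Oc2ccc(C#N)cc2)c1
F3 | step 3 | 4-{2-(benzyloxy)-5-[(E)-2-(3-hydroxyphenyl)ethenyl]phenoxy}benzonitrile | N#Cc1ccc(Oc2cc(/C=C/c3cccc(O)c3)ccc2OCc2ccccc2)cc1
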